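**Retrosynthetic overview**
1. C2–aryl bond, made last: the (2S)-flavanone comes from 5,7-dihydroxy-6-(1,1-dimethylallyl)chromone and (4-hydroxy-3-methoxyphenyl)boronic acid. A Rh/(S)-bisphosphine 1,4-addition sets the only stereocentre.
2. Rings A and C together: the chromone comes from one monocyclic 2-pyrone carrying a 4-ethoxy-2-oxobut-3-enyl chain. Lactone opening, C4a–C5 Claisen aromatisation and O1–C2 oxa-Michael/elimination run in one flask.
3. C4–C4a bond: the side chain comes from γ-acylation of the pyrone dianion with (E)-3-ethoxyacryloyl chloride.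
4. C6–tert-prenyl bond: [3,3] Claisen shift of the 4-O-prenyl ether of triacetic acid lactone, itself made by Mitsunobu reaction with prenol.
5. Ring order: a bought, sacrificial pyrone is converted into rings A and C at the same time. Ring B is bought with the boronic acid.

Assumption: LDA (THF solution) and Mg(OMe)2 (MeOH solution) are bought as such. The target SMILES encodes the (2S) enantiomer.

**Step 1**
Reactants: 1 4-hydroxy-6-methyl-2H-pyran-2-one (triacetic acid lactone); 2 3-methylbut-2-en-1-ol (prenol)
Product: 3 6-methyl-4-[(3-methylbut-2-en-1-yl)oxy]-2H-pyran-2-one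
Conditions: PPh3, DIAD, THF, 0 °C → rt
Reagents that add atoms: none
Why: Mitsunobu etherification, in which the acidic vinylogous-acid OH of 1 (pKa ≈ 5) is alkylated on O-4 by SN2 attack on the primary allylic oxyphosphonium salt, avoiding the C-3 alkylation seen with prenyl halides; no stereocentre is formed.

**Step 2**
Reactants: 3 6-methyl-4-[(3-methylbut-2-en-1-yl)oxy]-2H-pyran-2-one
Product: 4 4-hydroxy-6-methyl-3-(2-methylbut-3-en-2-yl)-2H-pyran-2-one
Conditions: Eu(fod)3 (10 mol %), PhMe, 90 °C
Reagents that add atoms: none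
Why: Lewis-acid-accelerated Claisen [3,3] rearrangement, in which the O4–C4=C3 allyl vinyl ether can only deliver the inverted allyl unit (1,1-dimethylallyl) to C-3, enolisation restores the pyrone, and the low temperature suppresses abnormal Claisen and dihydrofuran formation; no stereocentre is formed.

**Step 3**
Reactants: 4 4-hydroxy-6-methyl-3-(2-methylbut-3-en-2-yl)-2H-pyran-2-one; 5 (E)-3-ethoxyacryloyl chloride
Product: 7 6-[(3E)-4-ethoxy-2-oxobut-3-en-1-yl]-4-hydroxy-3-(2-methylbut-3-en-2-yl)-2H-pyran-2-one, via pyrone dianion 6 (not isolated)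
Conditions: 4 (2 equiv), LDA (4.2 equiv), THF, −78 → −30 °C; 5 (1 equiv), −78 °C; cold 1 M HCl
Reagents that add atoms: none
Why: Dianion γ-acylation (Claisen-type C-acylation of a 4-hydroxy-6-methyl-2-pyrone dianion), in which the last-formed, least stabilised charge on the C-6 methyl carbon reacts first, C-3 is blocked, the hard acid chloride is attacked 1,2 rather than at the β-ethoxy carbon, and the acidic product is deprotonated by the second equivalent of 6, which stops over-addition (4 is recovered); no stereocentre is formed.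

**Step 4 (key step)**
Reactants: 7 6-[(3E)-4-ethoxy-2-oxobut-3-en-1-yl]-4-hydroxy-3-(2-methylbut-3-en-2-yl)-2H-pyran-2-one
Product: 10 5,7-dihydroxy-6-(2-methylbut-3-en-2-yl)-4H-chromen-4-one, via triketo ester 8 (not isolated), via acylphloroglucinol 9 (not isolated)
Conditions: Mg(OMe)2 (4 equiv), MeOH, 65 °C; then 2 M HCl, rt
Reagents that add atoms: none
Why: Proposed new method: methoxide opens the enol lactone to the Mg-chelated triketo ester 8 (known Mg(OMe)2 methanolysis of 4-hydroxy-2-pyrones); its doubly activated C-6 methylene attacks the ester C-1 in a six-membered Claisen/Dieckmann closure that aromatises to ring A (9), which is the classical biomimetic pyrone → acylphloroglucinol transposition, the competing aldol mode being blocked by the tert-alkyl group; the unhindered ortho-phenoxide (the other is buttressed by the tert-alkyl group into the C=O chelate) then displaces ethoxide from the β-ethoxyenone by oxa-Michael addition/elimination (standard chromone closure, completed by the acid quench) to give ring C and the 6-substituted isomer in the same flask; before ring A forms the ethoxyenone exists as an unreactive dienolate; no stereocentre is formed.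

**Step 5**
Reactants: 10 5,7-dihydroxy-6-(2-methylbut-3-en-2-yl)-4H-chromen-4-one; 11 (4-hydroxy-3-methoxyphenyl)boronic acid
Product: 12 (2S)-5,7-dihydroxy-2-(4-hydroxy-3-methoxyphenyl)-6-(2-methylbut-3-en-2-yl)-2,3-dihydro-4H-chromen-4-one
Conditions: [Rh(OH)(cod)]2 (2.5 mol %), (S)-MeO-F12-BIPHEP (5.5 mol %), 11 (3 equiv), dioxane/H2O 10:1, 40 °C, no added base
Reagents that add atoms: none
Why: Hayashi–Miyaura asymmetric 1,4-addition, in which aryl–Rh(I) formed by base-free transmetalation to Rh–OH carbometalates the chromone C2=C3 on the C-2 Re face imposed by the (S)-biaryl bisphosphine (same sense as cyclohexenone → (S)-3-arylcyclohexanone) and water protonates the Rh enolate to give (2S), while the neutral medium keeps all phenols protonated (so the acceptor stays active and no chalcone-type racemisation occurs) and the isolated hindered vinyl group is not carbometalated.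

**Compound list**
1 | 4-hydroxy-6-methyl-2H-pyran-2-one (triacetic acid lactone) | CC1=CC(O)=CC(=O)O1 | starting material
2 | 3-methylbut-2-en-1-ol (prenol) | CC(C)=CCO | starting material
3 | 6-methyl-4-[(3-methylbut-2-en-1-yl)oxy]-2H-pyran-2-one | CC1=CC(OCC=C(C)C)=CC(=O)O1 | intermediate
4 | 4-hydroxy-6-methyl-3-(2-methylbut-3-en-2-yl)-2H-pyran-2-one | CC1=CC(O)=C(C(C)(C)C=C)C(=O)O1 | intermediate
5 | (E)-3-ethoxyacryloyl chloride | CCO/C=C/C(=O)Cl | starting material
6 | dilithium salt of 4 (4-oxide, 6-CH2 carbanion) | [Li+].[Li+].[CH2-]C1=CC([O-])=C(C(C)(C)C=C)C(=O)O1 | intermediate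
7 | 6-[(3E)-4-ethoxy-2-oxobut-3-en-1-yl]-4-hydroxy-3-(2-methylbut-3-en-2-yl)-2H-pyran-2-one | CCO/C=C/C(=O)CC1=CC(O)=C(C(C)(C)C=C)C(=O)O1 | intermediate
8 | methyl (8E)-9-ethoxy-2-(2-methylbut-3-en-2-yl)-3,5,7-trioxonon-8-enoate (C-2 configurationally labile, drawn as the keto form) | COC(=O)C(C(C)(C)C=C)C(=O)CC(=O)CC(=O)/C=C/OCC | intermediate
9 | (2E)-3-ethoxy-1-[2,4,6-trihydroxy-3-(2-methylbut-3-en-2-yl)phenyl]prop-2-en-1-one | CCO/C=C/C(=O)c1c(O)cc(O)c(C(C)(C)C=C)c1O | intermediate
10 | 5,7-dihydroxy-6-(2-methylbut-3-en-2-yl)-4H-chromen-4-one | O=c1ccoc2cc(O)c(C(C)(C)C=C)c(O)c12 | intermediate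
11 | (4-hydroxy-3-methoxyphenyl)boronic acid | COc1cc(B(O)O)ccc1O | starting material
12 | (2S)-5,7-dihydroxy-2-(4-hydroxy-3-methoxyphenyl)-6-(2-methylbut-3-en-2-yl)-2,3-dihydro-4H-chromen-4-one | C=CC(C)(C)c1c(O)cc2c(c1O)C(=O)C[C@@H](c1ccc(O)c(OC)c1)O2 | target

Total step count: 5. Longest linear sequence: 5 (1 → 3 → 4 → 7 → 10 → 12).

**Steps most likely to fail**

**Step 4.**
- Risks: the hindered lactone or ester may react slowly. The C-4 carbon of 8 could close onto the ethoxyenone terminus to give a resorcinol or 4,7-dihydroxycoumarin. Some 8-substituted chromone may also form.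
- Fallback: it sets out from 7 and comes back at 10. Only the lactone is opened (Mg(OMe)2, MeOH, rt) and the mixture is acidified at once.
- Triketo ester 8 then closes through its C-5 enol oxygen onto the ethoxyenone to give the γ-pyrone methyl 3,3-dimethyl-2-[(4-oxo-4H-pyran-2-yl)acetyl]pent-4-enoate F1.
- This fixes the ring-C oxygen para to the tert-alkyl-bearing carbon and makes the unwanted carbocyclisation geometrically impossible.
- A separate DBU-mediated (THF) Dieckmann closure of the vinylogous enolate onto the ester then builds ring A and gives 10 as the only regioisomer.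

**Step 5.**
- Risks: the acidic 7-OH and the p-hydroxyarylboronic acid may cause protodeboronation or tie up Rh as an aryloxide.
- Fallback: it sets out from 10 and comes back at 12. The 7-OH is masked with TBSOTf and 2,6-lutidine in CH2Cl2 at 0 °C; the chelated 5-OH stays free. This gives 7-[(tert-butyldimethylsilyl)oxy]-5-hydroxy-6-(2-methylbut-3-en-2-yl)-4H-chromen-4-one F2.
- The same Rh addition is run with commercial [4-(tert-butyldimethylsilyloxy)-3-methoxyphenyl]boronic acid to give the (2S)-7,4'-bis-O-TBS flavanone F3.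
- Both silyl ethers are cleaved with Et3N·3HF in THF, which is non-basic and does not racemise C-2, to reach 12.

**Step 3.**
- Risks: the acidic product quenches half of the dianion, and O-acylation or amine attack on the acid chloride may compete.
- Fallback: it sets out from 4 and comes back at 7. The chain is built as C2 + C1 with electrophiles that avoid these problems.
- Dianion 6 is treated with N-methoxy-N-methylacetamide; the stable tetrahedral adduct means no proton quench. This gives 4-hydroxy-3-(2-methylbut-3-en-2-yl)-6-(2-oxopropyl)-2H-pyran-2-one F4.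
- The trianion of F4 (LDA, 3.3 equiv) is formylated at the terminal methyl group with ethyl formate to give 4-[4-hydroxy-5-(2-methylbut-3-en-2-yl)-6-oxo-6H-pyran-2-yl]-3-oxobutanal F5.
- Enol etherification (EtOH, cat. PPTS, azeotropic removal of water) converts F5 into 7.

**Further compounds**
F1 | step 4 | methyl 3,3-dimethyl-2-[(4-oxo-4H-pyran-2-yl)acetyl]pent-4-enoate | COC(=O)C(C(C)(C)C=C)C(=O)CC1=CC(=O)C=CO1
F2 | step 5 | 7-[(tert-butyldimethylsilyl)oxy]-5-hydroxy-6-(2-methylbut-3-en-2-yl)-4H-chromen-4-one | O=c1ccoc2cc(O[Si](C)(C)C(C)(C)C)c(C(C)(C)C=C)c(O)c12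
F3 | step 5 | (2S)-7-[(tert-butyldimethylsilyl)oxy]-2-{4-[(tert-butyldimethylsilyl)oxy]-3-methoxyphenyl}-5-hydroxy-6-(2-methylbut-3-en-2-yl)-2,3-dihydro-4H-chromen-4-one | C=CC(C)(C)c1c(O[Si](C)(C)C(C)(C)C)cc2c(c1O)C(=O)C[C@@H](c1ccc(O[Si](C)(C)C(C)(C)C)c(OC)c1)O2
F4 | step 3 | 4-hydroxy-3-(2-methylbut-3-en-2-yl)-6-(2-oxopropyl)-2H-pyran-2-one | CC(=O)CC1=CC(O)=C(C(C)(C)C=C)C(=O)O1
F5 | step 3 | 4-[4-hydroxy-5-(2-methylbut-3-en-2-yl)-6-oxo-6H-pyran-2-yl]-3-oxobutanal | O=CCC(=O)CC1=CC(O)=C(C(C)(C)C=C)C(=O)O1
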